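**Retrosynthetic overview**

- The target is reached by hydrogenolysis of its tri-O-benzyl ether, which comes from the tertiary benzylic pinacol boronate by protodeboronation with retention.
- The strategy rests on the side-chain methine carbon on ring B, ortho to the ring-B oxygen, which carries a methyl group, a hydrogen and the CH2 bound to ring C. This 1,2-diarylprop-2-yl unit maps onto an aryl boronate, an isopropenyl group and an aryl triflate. It lies four bonds from the nearest oxolane stereocenter, across flat ring B, so only a catalyst can set it.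
- A palladium-catalysed conjunctive three-component coupling forms the ring B–methine bond by a 1,2-shift from boron and the CH2–ring C bond by reductive elimination.
- The ring-B boronate comes from the aryl bromide. The oxolane, the only ring built, is closed by acid cyclodehydration of a 1,4-diol at the ring-A benzylic carbon; its cis-dimethyl, aryl-trans-to-methyl pattern is a desymmetrised meso arrangement.
- The diol comes from a lactol and the ring-A Grignard reagent; the lactol comes from the lactone of a keto acid made by rhodium-catalysed enantioselective arylation of meso-2,3-dimethylsuccinic anhydride with the ring-B zinc reagent. Rings A, B and C are bought as arenes.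

Key step: step 9

Assumption: the ligand antipode named in step 9 is taken to give the configuration drawn; if a trial on a simple model substrate shows the opposite sense, the mirror-image ligand is used and nothing else changes. In step 2, a trial of the same kind shows which ligand antipode gives the configuration drawn.

**Step 1**
Reactants: 1 2-bromo-4-iodophenol
Product: 2 1-(benzyloxy)-2-bromo-4-iodobenzene
Conditions: BnBr, K2CO3, DMF, rt
Reagents that add atoms: benzyl bromide, BrCc1ccccc1
Why: Williamson ether synthesis on the phenoxide; carbonate does not touch either carbon–halogen bond.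

**Step 2**
Reactants: 2 1-(benzyloxy)-2-bromo-4-iodobenzene; 3 meso-2,3-dimethylsuccinic anhydride
Product: 6 (2S,3R)-4-[4-(benzyloxy)-3-bromophenyl]-2,3-dimethyl-4-oxobutanoic acid, via aryllithium 4 (not isolated), via arylzinc triflate 5 (not isolated)
Conditions: 2, n-BuLi, THF, −78 °C, short contact; Zn(OTf)2, −78 °C → rt; then 3, [Rh(cod)Cl]2 (cat.), t-Bu-PHOX (cat., using the enantiomer that gives 2S,3R), THF, 50 °C; aq. HCl
Reagents that add atoms: none
Why: Iodine–lithium exchange outruns bromine–lithium exchange at −78 °C, and the arylzinc made by transmetalation is acylated by one enantiotopic carbonyl of the meso anhydride under a monovalent rhodium–phosphinooxazoline catalyst (enantioselective anhydride desymmetrisation by acyl cross-coupling), the ligand choosing which C–O bond is cleaved so that the two untouched methine carbons emerge as (2S,3R).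

**Step 3**
Reactants: 6 (2S,3R)-4-[4-(benzyloxy)-3-bromophenyl]-2,3-dimethyl-4-oxobutanoic acid
Product: 8 (3S,4R,5R)-5-[4-(benzyloxy)-3-bromophenyl]-3,4-dimethyloxolan-2-one, via hydroxy acid 7 (not isolated)
Conditions: LiBH(s-Bu)3 (L-Selectride, 2.2 equiv), THF, −78 °C; then 2 M HCl, rt
Reagents that add atoms: none
Why: Felkin–Anh delivery of the bulky hydride to the aryl ketone, anti to the CH(CH3)CO2Li branch, should give the 3,4-anti (4R) carbinol, and acid lactonisation with retention then gives the lactone with the aryl group trans to the neighbouring methyl.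

**Step 4**
Reactants: 8 (3S,4R,5R)-5-[4-(benzyloxy)-3-bromophenyl]-3,4-dimethyloxolan-2-one
Product: 9 (3S,4R,5R)-5-[4-(benzyloxy)-3-bromophenyl]-3,4-dimethyloxolan-2-ol (mixture of anomers)
Conditions: i-Bu2AlH (1.1 equiv), CH2Cl2, −78 °C; aq. potassium sodium tartrate
Reagents that add atoms: none
Why: Partial reduction of a lactone to the lactol; the tetrahedral aluminium alkoxide is stable at −78 °C until work-up, and only the anomeric carbon, which is lost later, is new.

**Step 5**
Reactants: 9 (3S,4R,5R)-5-[4-(benzyloxy)-3-bromophenyl]-3,4-dimethyloxolan-2-ol; 10 1-(benzyloxy)-4-bromobenzene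
Product: 12 (1R,2R,3S)-1-[4-(benzyloxy)-3-bromophenyl]-4-[4-(benzyloxy)phenyl]-2,3-dimethylbutane-1,4-diol (both C4 epimers), via aryl Grignard reagent 11 (not isolated)
Conditions: 10, Mg, THF, reflux; then 9 (11 in 3 equiv), THF, 0 °C → rt; then H2O
Reagents that add atoms: none
Why: Grignard addition to the ring-opened hydroxy aldehyde form of the lactol after deprotonation by the first equivalent; the new ring-A carbinol needs no control because it is ionised in step 6, and a Grignard reagent, unlike an aryllithium, does not exchange with the ring-B bromide.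

**Step 6**
Reactants: 12 (1R,2R,3S)-1-[4-(benzyloxy)-3-bromophenyl]-4-[4-(benzyloxy)phenyl]-2,3-dimethylbutane-1,4-diol
Product: 13 (2R,3R,4S,5S)-2-[4-(benzyloxy)-3-bromophenyl]-5-[4-(benzyloxy)phenyl]-3,4-dimethyloxolane
Conditions: TsOH·H2O (cat.), CH2Cl2, 0 °C → rt
Reagents that add atoms: none
Why: Acid-catalysed SN1 cyclodehydration in which the more electron-rich ring-A carbinol ionises to a p-alkoxybenzylic cation that the ring-B hydroxyl captures with retention at its own carbon, the new ring-A center (5S) settling trans to the adjacent methyl both by the less strained closure and by reversible ionisation toward the most stable isomer.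

**Step 7**
Reactants: 13 (2R,3R,4S,5S)-2-[4-(benzyloxy)-3-bromophenyl]-5-[4-(benzyloxy)phenyl]-3,4-dimethyloxolane
Product: 15 2-{2-(benzyloxy)-5-[(2R,3R,4S,5S)-5-[4-(benzyloxy)phenyl]-3,4-dimethyloxolan-2-yl]phenyl}-4,4,5,5-tetramethyl-1,3,2-dioxaborolane, via aryllithium 14 (not isolated)
Conditions: n-BuLi, THF, −78 °C; i-PrOBpin, −78 °C → rt; then H2O
Reagents that add atoms: 2-isopropoxy-4,4,5,5-tetramethyl-1,3,2-dioxaborolane, CC(C)OB1OC(C)(C)C(C)(C)O1
Why: Bromine–lithium exchange followed by trapping of the aryllithium with the isopropoxy boronate (lithiation–borylation), fast enough at −78 °C to leave the benzyl ether and the oxolane untouched.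

**Step 8**
Reactants: 16 4-(benzyloxy)phenol
Product: 17 4-(benzyloxy)phenyl trifluoromethanesulfonate
Conditions: Tf2O, pyridine, CH2Cl2, 0 °C
Reagents that add atoms: trifluoromethanesulfonic anhydride, O=S(=O)(OS(=O)(=O)C(F)(F)F)C(F)(F)F
Why: O-Sulfonylation of a phenol with triflic anhydride in the presence of pyridine.

**Step 9**
Reactants: 15 ring-B pinacol boronate; 18 2-bromopropene; 17 4-(benzyloxy)phenyl trifluoromethanesulfonate
Product: 21 2-[(2R)-2-{2-(benzyloxy)-5-[(2R,3R,4S,5S)-5-[4-(benzyloxy)phenyl]-3,4-dimethyloxolan-2-yl]phenyl}-1-[4-(benzyloxy)phenyl]propan-2-yl]-4,4,5,5-tetramethyl-1,3,2-dioxaborolane, via isopropenyllithium 19 (not isolated), via boron ate complex 20 (not isolated)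
Conditions: 18, t-BuLi (2 equiv), Et2O, −78 °C; 15 (1 equiv), −78 °C → rt; solvent changed to THF; 17, Pd(OAc)2 (cat.), (Rp,Rp)-MandyPhos [1,1′-bis(di-3,5-xylylphosphino)-2,2′-bis((S)-α-dimethylaminobenzyl)ferrocene] (cat.), KOTf, THF, 60 °C
Reagents that add atoms: none
Why: Isopropenyllithium adds to boron of 15 to give ate complex 20; the cationic arylpalladium triflate from oxidative addition of 17 to zerovalent palladium binds the alkene and triggers a 1,2-shift of ring B from boron to the internal alkene carbon while the CH2 carbon bonds to divalent palladium, and reductive elimination then joins CH2 to ring C. The closest known reaction type is the enantioselective palladium-catalysed conjunctive cross-coupling of aryl(alkenyl)boron ate complexes with aryl triflates, including α-substituted alkenyl partners that give tertiary boronic esters. No ring is closed. The new boron-bearing quaternary carbon (R) is set only by the chiral ferrocenyl bisphosphine on palladium, which selects the alkene face; the oxolane stereocenters are too remote to interfere. The step needs carbon migration rather than pinacol-oxygen migration, the metallate shift rather than direct Suzuki-type transmetalation, and face selection; the first is inherent to aryl boronates, the second is favoured by the bisphosphine with a triflate counter-ion (KOTf removes the inhibiting bromide), and the third is the ligand's task. The ortho-benzyloxy group on the migrating ring adds bulk but also electron density, which should help the shift.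

**Step 10**
Reactants: 21 tertiary benzylic pinacol boronate
Product: 22 (2R,3R,4S,5S)-2-{4-(benzyloxy)-3-[(2R)-1-[4-(benzyloxy)phenyl]propan-2-yl]phenyl}-5-[4-(benzyloxy)phenyl]-3,4-dimethyloxolane
Conditions: Bu4NF·3H2O, toluene/n-pentane, 45 °C
Reagents that add atoms: none
Why: Fluoride- and water-promoted protodeboronation of a tertiary aryl dialkyl boronic ester, in which the boronate complex is protonated at carbon from the boron side in a non-polar medium, so boron is replaced by hydrogen with retention and the (R) methine results.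

**Step 11**
Reactants: 22 tri-O-benzyl ether
Product: 23 4-[(2R)-2-{2-hydroxy-5-[(2R,3R,4S,5S)-5-(4-hydroxyphenyl)-3,4-dimethyloxolan-2-yl]phenyl}propyl]phenol
Conditions: H2 (1 atm), 10% Pd/C, EtOAc, rt
Reagents that add atoms: none
Why: Hydrogenolysis of aryl benzyl ethers over palladium on carbon, which under neutral conditions at 1 atm should be much faster than cleavage of the benzylic C–O bonds of the oxolane.

**Compound list**

1 | 2-bromo-4-iodophenol | Oc1ccc(I)cc1Br | starting material
2 | 1-(benzyloxy)-2-bromo-4-iodobenzene | Brc1cc(I)ccc1OCc1ccccc1 | intermediate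
3 | meso-2,3-dimethylsuccinic anhydride | C[C@H]1C(=O)OC(=O)[C@H]1C | starting material
4 | [4-(benzyloxy)-3-bromophenyl]lithium | [Li]c1ccc(OCc2ccccc2)c(Br)c1 | intermediate
5 | [4-(benzyloxy)-3-bromophenyl]zinc triflate | O=S(=O)(O[Zn]c1ccc(OCc2ccccc2)c(Br)c1)C(F)(F)F | intermediate
6 | (2S,3R)-4-[4-(benzyloxy)-3-bromophenyl]-2,3-dimethyl-4-oxobutanoic acid | C[C@@H](C(=O)c1ccc(OCc2ccccc2)c(Br)c1)[C@H](C)C(=O)O | intermediate
7 | (2S,3R,4R)-4-[4-(benzyloxy)-3-bromophenyl]-4-hydroxy-2,3-dimethylbutanoic acid | C[C@@H]([C@@H](O)c1ccc(OCc2ccccc2)c(Br)c1)[C@H](C)C(=O)O | intermediate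
8 | (3S,4R,5R)-5-[4-(benzyloxy)-3-bromophenyl]-3,4-dimethyloxolan-2-one | C[C@@H]1[C@H](C)C(=O)O[C@H]1c1ccc(OCc2ccccc2)c(Br)c1 | intermediate
9 | (3S,4R,5R)-5-[4-(benzyloxy)-3-bromophenyl]-3,4-dimethyloxolan-2-ol, anomer mixture | C[C@@H]1[C@H](C)C(O)O[C@H]1c1ccc(OCc2ccccc2)c(Br)c1 | intermediate
10 | 1-(benzyloxy)-4-bromobenzene | Brc1ccc(OCc2ccccc2)cc1 | starting material
11 | [4-(benzyloxy)phenyl]magnesium bromide | Br[Mg]c1ccc(OCc2ccccc2)cc1 | intermediate
12 | (1R,2R,3S)-1-[4-(benzyloxy)-3-bromophenyl]-4-[4-(benzyloxy)phenyl]-2,3-dimethylbutane-1,4-diol, both C4 epimers | C[C@@H]([C@@H](O)c1ccc(OCc2ccccc2)c(Br)c1)[C@H](C)C(O)c1ccc(OCc2ccccc2)cc1 | intermediate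
13 | (2R,3R,4S,5S)-2-[4-(benzyloxy)-3-bromophenyl]-5-[4-(benzyloxy)phenyl]-3,4-dimethyloxolane | C[C@@H]1[C@H](C)[C@@H](c2ccc(OCc3ccccc3)cc2)O[C@H]1c1ccc(OCc2ccccc2)c(Br)c1 | intermediate
14 | {2-(benzyloxy)-5-[(2R,3R,4S,5S)-5-[4-(benzyloxy)phenyl]-3,4-dimethyloxolan-2-yl]phenyl}lithium | C[C@@H]1[C@H](C)[C@@H](c2ccc(OCc3ccccc3)cc2)O[C@H]1c1ccc(OCc2ccccc2)c([Li])c1 | intermediate
15 | 2-{2-(benzyloxy)-5-[(2R,3R,4S,5S)-5-[4-(benzyloxy)phenyl]-3,4-dimethyloxolan-2-yl]phenyl}-4,4,5,5-tetramethyl-1,3,2-dioxaborolane | C[C@@H]1[C@H](C)[C@@H](c2ccc(OCc3ccccc3)cc2)O[C@H]1c1ccc(OCc2ccccc2)c(B2OC(C)(C)C(C)(C)O2)c1 | intermediate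
16 | 4-(benzyloxy)phenol | Oc1ccc(OCc2ccccc2)cc1 | starting material
17 | 4-(benzyloxy)phenyl trifluoromethanesulfonate | O=S(=O)(Oc1ccc(OCc2ccccc2)cc1)C(F)(F)F | intermediate
18 | 2-bromopropene | C=C(C)Br | starting material
19 | isopropenyllithium | [Li]C(C)=C | intermediate
20 | lithium aryl(isopropenyl)pinacolatoborate, the ate complex of 15 | C[C@@H]1[C@H](C)[C@@H](c2ccc(OCc3ccccc3)cc2)O[C@H]1c1ccc(OCc2ccccc2)c([B-]2(C(C)=C)OC(C)(C)C(C)(C)O2)c1.[Li+] | intermediate
21 | 2-[(2R)-2-{2-(benzyloxy)-5-[(2R,3R,4S,5S)-5-[4-(benzyloxy)phenyl]-3,4-dimethyloxolan-2-yl]phenyl}-1-[4-(benzyloxy)phenyl]propan-2-yl]-4,4,5,5-tetramethyl-1,3,2-dioxaborolane | C[C@@H]1[C@H](C)[C@@H](c2ccc(OCc3ccccc3)cc2)O[C@H]1c1ccc(OCc2ccccc2)c([C@](B2OC(C)(C)C(C)(C)O2)(C)Cc2ccc(OCc3ccccc3)cc2)c1 | intermediate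
22 | (2R,3R,4S,5S)-2-{4-(benzyloxy)-3-[(2R)-1-[4-(benzyloxy)phenyl]propan-2-yl]phenyl}-5-[4-(benzyloxy)phenyl]-3,4-dimethyloxolane | C[C@@H]1[C@H](C)[C@@H](c2ccc(OCc3ccccc3)cc2)O[C@H]1c1ccc(OCc2ccccc2)c([C@H](C)Cc2ccc(OCc3ccccc3)cc2)c1 | intermediate
23 | 4-[(2R)-2-{2-hydroxy-5-[(2R,3R,4S,5S)-5-(4-hydroxyphenyl)-3,4-dimethyloxolan-2-yl]phenyl}propyl]phenol (CNP0232576.1) | C[C@@H]1[C@H](C)[C@@H](c2ccc(O)cc2)O[C@H]1c1ccc(O)c([C@H](C)Cc2ccc(O)cc2)c1 | target

**Step count**

Total: 11 steps. Longest linear sequence: 10 steps (steps 1–7 and 9–11, from 2-bromo-4-iodophenol); step 8 is a one-step side branch.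

**Steps most likely to fail, with fallbacks**

Step 9. The ortho-benzyloxy ring B may migrate sluggishly, so that direct Suzuki-type transfer of a boron substituent to palladium, or poor face selection at the isopropenyl group, takes over. The fallback sets out from 15 and returns at 22, setting the methine by hydrometalation of a 1,1-disubstituted alkene instead of a metallate shift. Suzuki–Miyaura coupling of 15 with 2-bromopropene 18 (Pd(dppf)Cl2, K3PO4, dioxane/H2O, 80 °C, sealed vessel) would give the isopropenyl arene F1. Copper hydride-catalysed enantioselective hydroboration (CuCl, NaOt-Bu, DTBM-SEGPHOS, pinacolborane, toluene, rt) would place boron on the terminal CH2 and set the methine, giving the primary pinacol boronate F2. B-alkyl Suzuki–Miyaura coupling of F2 with aryl bromide 10 (Pd(OAc)2, RuPhos, K3PO4, toluene/H2O, 90 °C) would then give 22, which goes on to step 11.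

Step 10. Protonolysis of the C–B bond may be slow at this electron-rich, ortho-alkoxy-substituted benzylic carbon, or configuration may leak through a loosely bound benzylic anion. The fallback sets out from 21 and returns at 22, re-setting the methine by catalyst-controlled hydrogenation. Oxidation with NaBO3·4H2O (THF/H2O, rt) would give the tertiary alcohol F3. Dehydration with the Burgess reagent (toluene, 50 °C) would give, after separation from minor alkene isomers, the (E)-trisubstituted stilbene F4. Asymmetric hydrogenation with the iridium phosphinooxazoline catalyst [Ir(cod)((S)-t-Bu-PHOX)]B[C6H3(CF3)2]4 (H2, 50 bar, CH2Cl2, rt; ligand antipode chosen for the R methine), which leaves benzyl ethers intact, would give 22.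

Step 3. Hydride delivery is governed by a single α-methyl stereocenter, so facial selectivity may be poor, and the basic hydride could epimerise the ketone α-carbon. The fallback sets out from 6 and returns at 8, replacing substrate control by reagent control. Esterification with Me3SiCHN2 (MeOH/toluene, rt) would give the methyl keto ester F5. Corey–Bakshi–Shibata reduction (Me-CBS oxazaborolidine, BH3·SMe2, THF, −20 °C; catalyst antipode chosen for the required C4 configuration) would give the (4R)-hydroxy ester F6, which closes to lactone 8 with catalytic TsOH in CH2Cl2.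

**Further compounds**

F1 | step 9 | (2R,3R,4S,5S)-2-[4-(benzyloxy)-3-(prop-1-en-2-yl)phenyl]-5-[4-(benzyloxy)phenyl]-3,4-dimethyloxolane | C[C@@H]1[C@H](C)[C@@H](c2ccc(OCc3ccccc3)cc2)O[C@H]1c1ccc(OCc2ccccc2)c(C(C)=C)c1
F2 | step 9 | 2-[(2R)-2-{2-(benzyloxy)-5-[(2R,3R,4S,5S)-5-[4-(benzyloxy)phenyl]-3,4-dimethyloxolan-2-yl]phenyl}propyl]-4,4,5,5-tetramethyl-1,3,2-dioxaborolane | C[C@@H]1[C@H](C)[C@@H](c2ccc(OCc3ccccc3)cc2)O[C@H]1c1ccc(OCc2ccccc2)c([C@H](C)CB2OC(C)(C)C(C)(C)O2)c1
F3 | step 10 | (2S)-2-{2-(benzyloxy)-5-[(2R,3R,4S,5S)-5-[4-(benzyloxy)phenyl]-3,4-dimethyloxolan-2-yl]phenyl}-1-[4-(benzyloxy)phenyl]propan-2-ol | C[C@@H]1[C@H](C)[C@@H](c2ccc(OCc3ccccc3)cc2)O[C@H]1c1ccc(OCc2ccccc2)c([C@](O)(C)Cc2ccc(OCc3ccccc3)cc2)c1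
F4 | step 10 | (2R,3R,4S,5S)-2-{4-(benzyloxy)-3-[(E)-1-[4-(benzyloxy)phenyl]prop-1-en-2-yl]phenyl}-5-[4-(benzyloxy)phenyl]-3,4-dimethyloxolane | C[C@@H]1[C@H](C)[C@@H](c2ccc(OCc3ccccc3)cc2)O[C@H]1c1ccc(OCc2ccccc2)c(/C(C)=C/c2ccc(OCc3ccccc3)cc2)c1
F5 | step 3 | methyl (2S,3R)-4-[4-(benzyloxy)-3-bromophenyl]-2,3-dimethyl-4-oxobutanoate | C[C@@H](C(=O)c1ccc(OCc2ccccc2)c(Br)c1)[C@H](C)C(=O)OC
F6 | step 3 | methyl (2S,3R,4R)-4-[4-(benzyloxy)-3-bromophenyl]-4-hydroxy-2,3-dimethylbutanoate | C[C@@H]([C@@H](O)c1ccc(OCc2ccccc2)c(Br)c1)[C@H](C)C(=O)OC
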